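- Late in the alder run, from 20.0 min to 30.0 min, Q averages 26.3% and shows no rise, while E averages 73.3%.

| flask | E | X | J | temperature | remark | time |
|---|---|---|---|---|---|---|
| alder | 1.5 M | 1 equiv | 0.5 mol% | 25 °C | the very flask that is asked about, followed so far |  |
| ash | 1.5 M | 1 equiv | 0.5 mol% | 20 °C | run made earlier |  |
| flask | 1.5 M | 1.00 equiv | 0.5 mol% | 25 °C |  | 30 min |

| run | time / min | Q / % | E / % |
|---|---|---|---|
| alder | 1.50 | 6 | 93 |
| alder | 5.00 | 17 | 81 |
| alder | 8.00 | 21 | 77 |
| alder | 12.0 | 22 | 76 |
| alder | 20.0 | 28 | 73 |
| alder | 25.0 | 27 | 75 |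
| alder | 30.0 | 24 | 72 |
| ash | 1.50 | 8 | 91 |
| ash | 5.00 | 18 | 79 |
| ash | 8.00 | 21 | 79 |
| ash | 12.0 | 29 | 72 |
| ash | 20.0 | 30 | 67 |
| ash | 25.0 | 30 | 66 |
| ash | 30.0 | 33 | 63 |

(each reading ± 2 percentage points)

- Q taken out counts as made
- the numbers in the tables scatter with a standard deviation of 2 percentage points
- steps that have been proposed: G -> J + Q; L -> J + Z; X + J <-> L; E + J -> D; E + J <-> G
- additions bring no volume worth counting

- dawn: at 30 min raise the temperature by 10 K, then wait 15 min
- dusk: at 30 min add J, 100% of the amount charged, then wait 15 min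
- spring: at 30 min take out 90% of the Q then present, then wait 15 min
- noon: change nothing and wait 15 min more

* Q, in percent of the E first charged, at 30 min
* the option that brings most further Q ("none" if no option brings more than 2 percentage points) (dawn / dusk / spring / noon / none)
* Q present, with what was taken out counted in, in percent of the E first charged, after dawn
* Q present, with what was taken out counted in, in percent of the E first charged, after noon

The proposed steps are E + J <-> G, G -> J + Q, X + J <-> L, L -> J + Z and E + J -> D.

My own ledger for alder, before the result: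

- Entry for E: Q plus unused E comes to 99.6% of the E charged, so the books close within the scatter of 2 percentage points. D and the bound forms hold at most the J charge, 0.5 mol%.
- Entry for J: with 73.3% of E unused, E is not what stops Q. J, lost to D with no proposed way back, acts as the effective limiting reagent.
- One J at its fork: both G and D start from E + J, so at fixed temperature E cancels from the odds as it falls. G returning to E + J and the detour through L bring J back unchanged.
- The ledger therefore closes on one number, the turnover number N, Q made per J charged, both as fractions of the E charged: 52.7. Each round then ends in D with a chance of about 1.90%.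
- N belongs to one temperature: ash at 20 °C averages 31.0% late, more than alder.
- My reckoning puts Q at 26.3% at 30 min. Dawn, spring and noon act on J that the flat late readings no longer show at work. Dusk's fresh J should add N times its charge, 26 points, more than the margin.
- The forecast gives 26% now, dusk as best, 26.6% after dawn and 26.4% after noon, holding that “Fresh J should give another burst”.

The alder flask gives 26.5% now, dusk as best, 26.6% after dawn and 26.6% after noon.

    G → J + Q (k = 0.830 s⁻¹, Ea = 67.0 kJ mol⁻¹)
    L → J + Z (k = 7.80 s⁻¹, Ea = 58.0 kJ mol⁻¹)
    X + J ⇌ L (K = 120 M⁻¹, k = 0.710 M⁻¹ s⁻¹, Ea = 63.0 kJ mol⁻¹, ΔH = −44.0 kJ mol⁻¹)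
    E + J → D (k = 0.00390 M⁻¹ s⁻¹, Ea = 63.0 kJ mol⁻¹)
    E + J ⇌ G (K = 0.290 M⁻¹, k = 1.50 M⁻¹ s⁻¹, Ea = 37.0 kJ mol⁻¹, ΔH = −46.0 kJ mol⁻¹)
    (constants at 25 °C)

- In alder, Q and D grew together while J still cycled: at 3.00 min D held 48.8% of the catalyst with Q at 13.0%, and at 15.0 min D held 95.5% with Q at 25.4%. With D at 99.8% at 30.0 min, Q stood at 26.5%, and by 300 min it had reached 26.6%, beside 72.9% of E. Dusk's new J added 24 points in 15 min, against the 26 points reckoned from N. For the forecast's 26% to go wrong, a run would have to show a shift like the computed one: Q at 30 min moves 5 points from 26.5% with alder's J at 0.41 mol% or 0.59 mol%.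
- With J at 1.2 mol% and the same temperature, N gives 63.2% of Q. That neighbour flask computes to 62.8%, with 36% of E left.

All runs were computed for substances that don't exist; noise was put on by code.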